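**Plan**

- Retrosynthesis: the C3 arm's ketone is taken back to a propargylic alcohol, the alkyne–benzoyl bond of the C5 arm is cut, then the C3–alkyne bond (Sonogashira coupling at a 3-iodofuran), and last the furan itself at C4–CH3 and O1–C2.
- Enabling feature: on the furan, the methyl-bearing C4 lies β to C2 (the phenyl-bearing carbon, a former benzoyl carbonyl) and next to C5, which carries an alkyne. O1–C5 can therefore begin as a carbinol flanked by a benzoyl ynone and a silylalkyne, and the methyl can enter as a nucleophile.
- Forward: an open chain is joined from an ynal, an ethynyl Grignard reagent and a Weinreb amide (steps 1–2). Methyl cuprate addition and acid close the only ring, the furan (step 3). C3 iodination, alkynylation, desilylation, benzoylation of the C5 alkyne and oxidation finish the two arms (steps 4–8).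
- Stereochemistry: the target has no stereocentre; every carbinol centre carried through the route is racemic and ends as an sp2 carbon.

Key step: step 3

Remark: all hydroxyl-bearing carbons are used as racemates because each becomes an sp2 carbon of the achiral target, and aldehyde 1 is taken as a purchased reagent.

**Route**

Step 1
Reactants: 1 3-(triisopropylsilyl)propynal; 2 ethynylmagnesium bromide
Product: 3 1-(triisopropylsilyl)penta-1,4-diyn-3-ol (racemic)
Conditions: 2 (0.5 M in THF, 1.2 equiv), THF, −78 → 0 °C; cold 1 M aq HCl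
Reagents that add atoms: none
Why: 1,2-Addition of an alkynyl Grignard reagent to the aldehyde, the only electrophile present, should give the skipped diynol, whose racemic carbinol carbon later becomes furan C5.

Step 2
Reactants: 3 1-(triisopropylsilyl)penta-1,4-diyn-3-ol; 4 N-methoxy-N-methylbenzamide
Product: 7 4-hydroxy-1-phenyl-6-(triisopropylsilyl)hexa-2,5-diyn-1-one (racemic), via dilithiated diynol 5 (not isolated), via tetrahedral amide adduct 6 (not isolated)
Conditions: n-BuLi (2.05 equiv), THF, −78 °C; 4 (1.2 equiv), −78 → −20 °C; poured into cold 1 M aq HCl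
Reagents that add atoms: none
Why: Weinreb ketone synthesis with a lithium acetylide: the second equivalent of base lithiates the terminal alkyne of the alkoxide to give 5, the chelated adduct 6 cannot accept a second nucleophile, and the inverse acidic quench protonates the liberated amine before it can add to the ynone.

Step 3
Reactants: 7 4-hydroxy-1-phenyl-6-(triisopropylsilyl)hexa-2,5-diyn-1-one
Product: 10 triisopropyl[(3-methyl-5-phenylfuran-2-yl)ethynyl]silane, via hydroxy enone 8 (not isolated), via cyclic hemiketal 9 (not isolated)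
Conditions: Me2CuLi (2.5 equiv, from CuI and MeLi, Et2O, 0 °C), Et2O/THF, −78 °C; then 2 M aq HCl, −78 °C → rt
Reagents that add atoms: lithium dimethylcuprate, [Li+].C[Cu-]C (made in the flask from methyllithium, C[Li], and CuI)
Why: Conjugate addition of a lithium dialkylcuprate to an ynone followed by acid-catalysed cyclodehydration of the γ-hydroxy enone, the ketone counterpart of the familiar butenolide synthesis from γ-hydroxy ynoates: one equivalent of Me2CuLi is spent on the hydroxyl, a second carbocuprates the triple bond so that methyl ends on the carbon β to the benzoyl group (future C4), and protonation gives enone 8. Syn addition places the carbinol and the benzoyl group cis (Z), and the acid equilibrates any E isomer that arises through the allenolate. The hydroxyl then adds to the ketone carbonyl in a 5-exo-trig closure (O1–C2) to hemiketal 9, which loses water to give the aromatic furan 10. No stereocentre is formed, and the racemic carbinol carbon becomes sp2 C5. The step needs 1,4- rather than 1,2-addition and reaction at the ynone rather than at the silylalkyne: the soft cuprate and the fact that only the benzoyl-conjugated triple bond is an acceptor secure both, while the lithium alkoxide is too poor a leaving group for SN2' displacement to an allene.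

Step 4
Reactants: 10 triisopropyl[(3-methyl-5-phenylfuran-2-yl)ethynyl]silane
Product: 11 [(4-iodo-3-methyl-5-phenylfuran-2-yl)ethynyl]triisopropylsilane
Conditions: NIS (1.1 equiv), DMF, 0 °C → rt, dark
Reagents that add atoms: N-iodosuccinimide, O=C1CCC(=O)N1I
Why: Electrophilic aromatic iodination should take place at the single free furan position, which is far more electron-rich than the phenyl ring, while the bulky silylalkyne is inert to N-iodosuccinimide in the absence of silver salts.

Step 5
Reactants: 11 [(4-iodo-3-methyl-5-phenylfuran-2-yl)ethynyl]triisopropylsilane; 12 but-3-yn-2-ol (racemic)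
Product: 13 4-{4-methyl-2-phenyl-5-[(triisopropylsilyl)ethynyl]furan-3-yl}but-3-yn-2-ol (racemic)
Conditions: 12 (1.5 equiv), PdCl2(PPh3)2 (5 mol %), CuI (10 mol %), Et3N, THF, degassed, 50 °C
Reagents that add atoms: none
Why: Sonogashira coupling: oxidative addition of zerovalent palladium into the furyl carbon–iodine bond and transmetalation from the copper acetylide of 12 are routine for 3-iodofurans, and the free hydroxyl and the silylalkyne are tolerated.

Step 6
Reactants: 13 4-{4-methyl-2-phenyl-5-[(triisopropylsilyl)ethynyl]furan-3-yl}but-3-yn-2-ol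
Product: 14 4-(5-ethynyl-4-methyl-2-phenylfuran-3-yl)but-3-yn-2-ol (racemic)
Conditions: Bu4NF (1.1 equiv), wet THF, 0 °C; used without storage
Reagents that add atoms: none
Why: Fluoride-induced protodesilylation of an alkynylsilane should free the terminal alkyne, as no other silicon group is present and the propargylic alcohol is untouched.

Step 7
Reactants: 14 4-(5-ethynyl-4-methyl-2-phenylfuran-3-yl)but-3-yn-2-ol; 4 N-methoxy-N-methylbenzamide
Product: 17 3-[4-(3-hydroxybut-1-yn-1-yl)-3-methyl-5-phenylfuran-2-yl]-1-phenylprop-2-yn-1-one (racemic), via dilithiated alkynol 15 (not isolated), via tetrahedral amide adduct 16 (not isolated)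
Conditions: n-BuLi (2.05 equiv), THF, −78 °C; 4 (1.3 equiv), −78 → −20 °C; poured into cold 1 M aq HCl
Reagents that add atoms: none
Why: Weinreb ketone synthesis on the alkoxide–acetylide dianion 15: only the carbanion attacks the amide, the chelated adduct 16 blocks a second addition, and the cold acidic quench releases the ynone while keeping the liberated amine protonated.

Step 8
Reactants: 17 3-[4-(3-hydroxybut-1-yn-1-yl)-3-methyl-5-phenylfuran-2-yl]-1-phenylprop-2-yn-1-one
Product: 18 Capillaridin A, 4-[4-methyl-5-(3-oxo-3-phenylprop-1-yn-1-yl)-2-phenylfuran-3-yl]but-3-yn-2-one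
Conditions: activated MnO2 (20 equiv), CH2Cl2, rt
Reagents that add atoms: none
Why: MnO2 oxidation of a propargylic alcohol should dehydrogenate the activated secondary carbinol under neutral heterogeneous conditions that leave the furan and the existing ynone alone, and it removes the last stereocentre.

**Compound list**

1 | 3-(triisopropylsilyl)propynal | O=CC#C[Si](C(C)C)(C(C)C)C(C)C | starting material
2 | ethynylmagnesium bromide | C#C[Mg]Br | starting material
3 | 1-(triisopropylsilyl)penta-1,4-diyn-3-ol (racemic) | OC(C#C)C#C[Si](C(C)C)(C(C)C)C(C)C | intermediate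
4 | N-methoxy-N-methylbenzamide | CON(C)C(=O)c1ccccc1 | starting material
5 | lithium 1-lithio-5-(triisopropylsilyl)penta-1,4-diyn-3-olate (dilithiated 3, racemic, formed in the flask) | [Li]C#CC(O[Li])C#C[Si](C(C)C)(C(C)C)C(C)C | intermediate
6 | dilithium 1-[methoxy(methyl)amino]-1-phenyl-6-(triisopropylsilyl)hexa-2,5-diyne-1,4-diolate (tetrahedral adduct of 5 and 4, diastereomer mixture, formed in the flask) | CON(C)C(O[Li])(C#CC(O[Li])C#C[Si](C(C)C)(C(C)C)C(C)C)c1ccccc1 | intermediate
7 | 4-hydroxy-1-phenyl-6-(triisopropylsilyl)hexa-2,5-diyn-1-one (racemic) | O=C(C#CC(O)C#C[Si](C(C)C)(C(C)C)C(C)C)c1ccccc1 | intermediate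
8 | (Z)-4-hydroxy-3-methyl-1-phenyl-6-(triisopropylsilyl)hex-2-en-5-yn-1-one (racemic, formed in the flask; the E isomer equilibrates into it under acid) | O=C(/C=C(C)\C(O)C#C[Si](C(C)C)(C(C)C)C(C)C)c1ccccc1 | intermediate
9 | 4-methyl-2-phenyl-5-[(triisopropylsilyl)ethynyl]-2,5-dihydrofuran-2-ol (diastereomer mixture, formed in the flask) | CC1=CC(O)(c2ccccc2)OC1C#C[Si](C(C)C)(C(C)C)C(C)C | intermediate
10 | triisopropyl[(3-methyl-5-phenylfuran-2-yl)ethynyl]silane | Cc1cc(-c2ccccc2)oc1C#C[Si](C(C)C)(C(C)C)C(C)C | intermediate
11 | [(4-iodo-3-methyl-5-phenylfuran-2-yl)ethynyl]triisopropylsilane | Cc1c(I)c(-c2ccccc2)oc1C#C[Si](C(C)C)(C(C)C)C(C)C | intermediate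
12 | but-3-yn-2-ol (racemic) | CC(O)C#C | starting material
13 | 4-{4-methyl-2-phenyl-5-[(triisopropylsilyl)ethynyl]furan-3-yl}but-3-yn-2-ol (racemic) | CC(O)C#Cc1c(-c2ccccc2)oc(C#C[Si](C(C)C)(C(C)C)C(C)C)c1C | intermediate
14 | 4-(5-ethynyl-4-methyl-2-phenylfuran-3-yl)but-3-yn-2-ol (racemic) | CC(O)C#Cc1c(-c2ccccc2)oc(C#C)c1C | intermediate
15 | lithium 4-[5-(lithioethynyl)-4-methyl-2-phenylfuran-3-yl]but-3-yn-2-olate (dilithiated 14, racemic, formed in the flask) | CC(O[Li])C#Cc1c(-c2ccccc2)oc(C#C[Li])c1C | intermediate
16 | dilithium alkoxide of the tetrahedral adduct of 15 and 4, carrying the 1-[methoxy(methyl)amino]-1-phenylprop-2-yn-1-olate unit on furan C5 (diastereomer mixture, formed in the flask) | CC(O[Li])C#Cc1c(-c2ccccc2)oc(C#CC(O[Li])(N(C)OC)c2ccccc2)c1C | intermediate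
17 | 3-[4-(3-hydroxybut-1-yn-1-yl)-3-methyl-5-phenylfuran-2-yl]-1-phenylprop-2-yn-1-one (racemic) | CC(O)C#Cc1c(-c2ccccc2)oc(C#CC(=O)c2ccccc2)c1C | intermediate
18 | Capillaridin A, 4-[4-methyl-5-(3-oxo-3-phenylprop-1-yn-1-yl)-2-phenylfuran-3-yl]but-3-yn-2-one | CC(=O)C#Cc1c(-c2ccccc2)oc(C#CC(=O)c2ccccc2)c1C | target

**Step count and risks**

Total steps: 8. Longest linear sequence: 8 steps (1 → 18).

Steps most likely to fail:

1. Step 3. The alkoxide formed from the free hydroxyl may trigger propargyl–allenyl or redox isomerisation at the doubly propargylic carbinol before methyl transfer, and an E-configured enone may close only slowly. The fallback sets out from 7 and returns at 10. Aqueous hydrogen iodide in toluene at room temperature should add iodide to the ynone to give 4-hydroxy-3-iodo-1-phenyl-6-(triisopropylsilyl)hex-2-en-5-yn-1-one F1. Under the same acid F1 equilibrates its alkene isomers and cyclodehydrates to triisopropyl[(3-iodo-5-phenylfuran-2-yl)ethynyl]silane F2. Negishi coupling of F2 with MeZnCl under Pd(PPh3)4 in THF then forms the C4–CH3 bond on the closed ring and gives 10. The same two bonds are made, with no strong base near the carbinol.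

2. Step 2. The dianion or the hydroxy ynone may isomerise at the doubly propargylic position, and the amine liberated on work-up may add to the ynone in conjugate fashion. The fallback sets out from 3 and returns at 7. Silylation (Et3SiCl, imidazole, CH2Cl2) should give triethyl{[1-(triisopropylsilyl)penta-1,4-diyn-3-yl]oxy}silane F3. One equivalent of n-BuLi in THF at −78 °C gives {3-[(triethylsilyl)oxy]-5-(triisopropylsilyl)penta-1,4-diyn-1-yl}lithium F4, which is added to benzaldehyde to give 1-phenyl-4-[(triethylsilyl)oxy]-6-(triisopropylsilyl)hexa-2,5-diyn-1-ol F5. MnO2 in CH2Cl2 oxidises the benzylic propargylic alcohol to 1-phenyl-4-[(triethylsilyl)oxy]-6-(triisopropylsilyl)hexa-2,5-diyn-1-one F6. Dilute HCl in aqueous THF at 0 °C cleaves the silyl ether and gives 7. The ynone is thus generated under neutral conditions, with neither an amine nor a neighbouring alkoxide present.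

3. Step 7. Acylation of the sensitive ethynylfuran dianion may be incomplete, and the amine released when the adduct collapses may add to the doubly activated ynone during the quench. The fallback sets out from 14 and returns at 18. Dianion 15 is added to benzaldehyde in THF at −78 °C to give 4-[5-(3-hydroxy-3-phenylprop-1-yn-1-yl)-4-methyl-2-phenylfuran-3-yl]but-3-yn-2-ol F7 as a diastereomer mixture. Excess activated MnO2 in CH2Cl2 then oxidises both propargylic alcohols in one operation and gives 18 directly.

**Further compounds**

F1 | step 3 | 4-hydroxy-3-iodo-1-phenyl-6-(triisopropylsilyl)hex-2-en-5-yn-1-one (racemic, alkene isomer mixture, formed in the flask) | O=C(C=C(I)C(O)C#C[Si](C(C)C)(C(C)C)C(C)C)c1ccccc1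
F2 | step 3 | triisopropyl[(3-iodo-5-phenylfuran-2-yl)ethynyl]silane | Ic1cc(-c2ccccc2)oc1C#C[Si](C(C)C)(C(C)C)C(C)C
F3 | step 2 | triethyl{[1-(triisopropylsilyl)penta-1,4-diyn-3-yl]oxy}silane (racemic) | CC[Si](CC)(CC)OC(C#C)C#C[Si](C(C)C)(C(C)C)C(C)C
F4 | step 2 | {3-[(triethylsilyl)oxy]-5-(triisopropylsilyl)penta-1,4-diyn-1-yl}lithium (racemic, formed in the flask) | [Li]C#CC(O[Si](CC)(CC)CC)C#C[Si](C(C)C)(C(C)C)C(C)C
F5 | step 2 | 1-phenyl-4-[(triethylsilyl)oxy]-6-(triisopropylsilyl)hexa-2,5-diyn-1-ol (diastereomer mixture) | OC(C#CC(O[Si](CC)(CC)CC)C#C[Si](C(C)C)(C(C)C)C(C)C)c1ccccc1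
F6 | step 2 | 1-phenyl-4-[(triethylsilyl)oxy]-6-(triisopropylsilyl)hexa-2,5-diyn-1-one (racemic) | O=C(C#CC(O[Si](CC)(CC)CC)C#C[Si](C(C)C)(C(C)C)C(C)C)c1ccccc1
F7 | step 7 | 4-[5-(3-hydroxy-3-phenylprop-1-yn-1-yl)-4-methyl-2-phenylfuran-3-yl]but-3-yn-2-ol (diastereomer mixture) | CC(O)C#Cc1c(-c2ccccc2)oc(C#CC(O)c2ccccc2)c1C
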